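One number is worth watching in this series, 0.895: the branching number ρ, the rate constant of the second addition times the partner as charged, divided by the forward rate constant of isomerisation. It is a selectivity factor, and it tells how many molecules of single product go on to double product for each that becomes isomer of the product.

the same everywhere: time 30 min
- Monday's: substrate 20 mM (fed, over 6.0 min); partner 60.0 mM; temperature 25 °C; all else is in the flask from the start; the feed brings no volume worth counting
- Wednesday's: substrate 20 mM; partner 60.0 mM (fed, over 25 min); temperature 25 °C; all else is in the flask from the start; the feed brings no volume worth counting
- Saturday's: substrate 20 mM (fed, over 25 min); partner 60.0 mM; the addition at 5 °C, then warmed to 25 °C; the feed brings no volume worth counting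
- Thursday's: substrate 20 mM; partner 60.0 mM; temperature 25 °C; everything together at the start

- the flask that comes out highest in amount of double product, in percent of the substrate charged; "all alike" if 1.5 percentage points covers them all (Monday's / Wednesday's / Saturday's / Thursday's / all alike)
- amount of double product at the end, in percent of the substrate charged, Monday's
- amount of double product at the end, in percent of the substrate charged, Wednesday's
- amount of double product at the end, in percent of the substrate charged, Saturday's
- amount of double product at the end, in percent of the substrate charged, Thursday's

- all constants are for 25 °C and move with temperature by the activation energies and enthalpies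

    substrate + partner → single product + by-product (k1 = 0.024 /M/s, Ea1 = 44.0 kJ/mol)
    substrate + partner → other mono adduct + by-product (k2 = 0.0053 /M/s, Ea2 = 53.0 kJ/mol)
    partner + single product → double product + by-product (k3 = 0.0097 /M/s, Ea3 = 72.0 kJ/mol)
    partner + other mono adduct → double product + by-product (k4 = 0.0098 /M/s, Ea4 = 71.0 kJ/mol)
    partner → decomposed reagent (k5 = 2.7 × 10⁻⁴ /s, Ea5 = 82.0 kJ/mol)
    single product ⇌ isomer of the product (K6 = 3.8, k6 = 6.5 × 10⁻⁴ /s, Ea6 = 78.0 kJ/mol, ΔH6 = −41.0 kJ/mol)
    (constants at 25 °C)

We reckon the end state first. With the partner as charged, single product has a half-life of 20 min by the second addition and 18 min by isomerisation. Because that race is close and ρ lies below one, we expect isomer of the product to stand somewhat above double product, at a ratio near ρ, in Thursday's, Monday's and Saturday's flasks, which hold the partner from the start.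

But ρ gives a split and no amount, so one number is not enough, and the clock has to rank the flasks. Thursday's flask has the whole 30 min. Monday's feed delays the average substrate by 3.00 min, so we put it just behind. In Wednesday's flask only half the partner has been fed at mid-feed, and part of that has already reacted or decomposed, so ρ there lies under 0.448 at that moment. Saturday's flask has 5.00 min of warmth after the feed, well short of the second addition's half-life, so we put it last.

The forecast names Thursday's at 21%, then Monday's at 19.5%, Wednesday's at 12.8% and Saturday's at 5.6%, holding that “the flask with the most partner and mono adduct together for longest” leads. The simulation gives Thursday's highest at 21.3%, then Monday's at 18.5%, Wednesday's at 12.1% and Saturday's at 5.53%, which is the order we reckoned. Double product over isomer of the product reads 0.761 in Thursday's flask and 0.910 in Saturday's at 30.0 min.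

Now take Saturday's recipe with 100 mM of partner. There ρ becomes 1.49, above one, so double product should overtake isomer of the product, although the warm stretch stays 5.00 min. That neighbour flask ends with 12.7% double product against 8.17% isomer of the product, a ratio of 1.55. It holds 39.9% as single product at 30.0 min.

Its constants were chosen freely; no experiment stands behind them.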